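**Strategy.** The route rests on cutting the five-membered ring of the indole at C3a–C3 and N1–C2. Because C3 carries the oxazol-5-yl group and C2 only hydrogen, both bonds can be made in one palladium-catalysed Larock heteroannulation of an ortho-iodoaniline, whose iodine sits between NH2 and OMe and so fixes the 4-methoxy-6-bromo pattern, with an alkyne bearing the complete 2-(5-bromo-1-SEM-pyrrol-2-yl)oxazol-5-yl unit at one end and a trimethylsilyl group at the other. The silyl group steers the oxazole to C3, ends at C2 and leaves with the SEM group under fluoride in the final step.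

Key step: step 9

Assumption: 2-bromo-1,3-oxazole (9) is taken as a purchasable building block; SEM stands for 2-(trimethylsilyl)ethoxymethyl; the target has no stereocentre, so no stereocontrol is required.

**Route**

Step 1
Reactants: 1 2-methoxy-6-nitroaniline
Product: 2 4-bromo-2-methoxy-6-nitroaniline
Conditions: NBS (1.05 equiv), MeCN, 0 °C to rt
Reagents that add atoms: N-bromosuccinimide, O=C1CCC(=O)N1Br
Why: Electrophilic aromatic bromination: the amino group is the strongest director and both of its ortho positions are occupied, so NBS should substitute only the para carbon C4.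

Step 2
Reactants: 2 4-bromo-2-methoxy-6-nitroaniline
Product: 4 5-bromo-2-iodo-1-methoxy-3-nitrobenzene, via arenediazonium hydrogensulfate 3 (not isolated)
Conditions: NaNO2, conc. H2SO4/AcOH, 0–5 °C; then KI, H2O, 0 °C to rt
Reagents that add atoms: potassium iodide, [K+].[I-]
Why: Sandmeyer-type iododediazoniation: nitrosylsulfuric acid diazotises the weakly basic ortho-nitroaniline and iodide then replaces N2 by electron transfer without a copper salt, placing iodine between the methoxy and nitro groups.

Step 3
Reactants: 4 5-bromo-2-iodo-1-methoxy-3-nitrobenzene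
Product: 5 5-bromo-2-iodo-3-methoxyaniline
Conditions: Fe powder, AcOH/EtOH, 70 °C
Reagents that add atoms: none
Why: Béchamp reduction: iron in acetic acid reduces the nitro group by stepwise electron and proton transfer and is known to leave aryl iodides and bromides untouched, unlike catalytic hydrogenation.

Step 4
Reactants: 6 1H-pyrrole
Product: 8 1-SEM-pyrrole (1-{[2-(trimethylsilyl)ethoxy]methyl}-1H-pyrrole), via sodium pyrrolide 7 (not isolated)
Conditions: NaH, DMF, 0 °C; then SEMCl, 0 °C to rt
Reagents that add atoms: 2-(trimethylsilyl)ethoxymethyl chloride, C[Si](C)(C)CCOCCl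
Why: N-alkylation of the pyrrolide anion (SN2 on the chloromethyl ether): the sodium salt in DMF reacts at nitrogen, and the resulting SEM group survives organolithiums, amide bases and hot carbonate.

Step 5
Reactants: 8 1-SEM-pyrrole; 9 2-bromo-1,3-oxazole
Product: 12 2-(1-SEM-pyrrol-2-yl)-1,3-oxazole, via 2-lithio-1-SEM-pyrrole 10 (not isolated), via (1-SEM-pyrrol-2-yl)zinc chloride 11 (not isolated)
Conditions: n-BuLi, DME, −5 °C; ZnCl2, THF, −5 °C to rt; then 9, Pd(PPh3)4 (5 mol %), THF, 60 °C
Reagents that add atoms: none
Why: Directed α-lithiation followed by Negishi cross-coupling: the SEM oxygen guides n-BuLi to C2 of the pyrrole, the zinc reagent tolerates the oxazole, and the C2–Br bond of 9 is strongly activated toward oxidative addition to zerovalent palladium.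

Step 6
Reactants: 12 2-(1-SEM-pyrrol-2-yl)-1,3-oxazole
Product: 13 2-(5-bromo-1-SEM-pyrrol-2-yl)-1,3-oxazole
Conditions: NBS (1.0 equiv), THF, −78 °C to 0 °C, dark
Reagents that add atoms: N-bromosuccinimide, O=C1CCC(=O)N1Br
Why: Electrophilic aromatic bromination of an N-alkylpyrrole: the only free α-position (C5) is the most nucleophilic carbon in the molecule, so one equivalent of NBS at low temperature should brominate there and leave the electron-poor oxazole untouched.

Step 7
Reactants: 13 2-(5-bromo-1-SEM-pyrrol-2-yl)-1,3-oxazole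
Product: 15 2-(5-bromo-1-SEM-pyrrol-2-yl)-5-iodo-1,3-oxazole, via 5-lithiooxazole 14 (not isolated)
Conditions: LiN(i-Pr)2 (1.1 equiv), THF, −78 °C; then I2, −78 °C to 0 °C; aq Na2S2O3
Reagents that add atoms: iodine, II
Why: Deprotonation–iodination (lithiation with electrophilic quench): C5–H next to the ring oxygen is the most acidic C–H once C2 of the oxazole is substituted, and an amide base, unlike an alkyllithium, does not exchange the pyrrolyl bromide.

Step 8
Reactants: 15 2-(5-bromo-1-SEM-pyrrol-2-yl)-5-iodo-1,3-oxazole; 16 trimethylsilylacetylene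
Product: 17 2-(5-bromo-1-SEM-pyrrol-2-yl)-5-[(trimethylsilyl)ethynyl]-1,3-oxazole
Conditions: PdCl2(PPh3)2 (3 mol %), CuI (5 mol %), Et3N, THF, rt
Reagents that add atoms: none
Why: Sonogashira coupling: the electron-poor oxazolyl C–I bond adds to zerovalent palladium at room temperature, where the electron-rich pyrrolyl C–Br bond stays inert.

Step 9
Reactants: 5 5-bromo-2-iodo-3-methoxyaniline (1.2 equiv); 17 2-(5-bromo-1-SEM-pyrrol-2-yl)-5-[(trimethylsilyl)ethynyl]-1,3-oxazole
Product: 18 6-bromo-3-[2-(5-bromo-1-SEM-pyrrol-2-yl)-1,3-oxazol-5-yl]-4-methoxy-2-(trimethylsilyl)-1H-indole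
Conditions: Pd(OAc)2 (10 mol %), LiCl (1 equiv), Na2CO3 (3 equiv), DMF, 100 °C, Ar
Reagents that add atoms: none
Why: Zerovalent palladium, formed in the flask from Pd(OAc)2 and held as a chloride-ligated species by LiCl, inserts into the C–I bond of 5, the alkyne of 17 undergoes syn carbopalladation, and binding of the neighbouring NH2 to palladium followed by C–N reductive elimination releases the indole and returns the catalyst. The closest known reaction type is the Larock indole synthesis of ortho-iodoanilines with aryl silyl alkynes, which gives 2-silyl-3-arylindoles. The five-membered ring is closed as a formal [3+2] annulation: C3a–C3 forms in the intermolecular insertion and N1–C2 forms intramolecularly by reductive elimination from a six-membered azapalladacycle, so no cyclisation onto an arene C–H is involved and the 4-OMe/6-Br pattern is inherited unchanged from 5. No stereocentre is created. Regioselectivity is needed in the insertion and is secured by the trimethylsilyl group, which is larger than the flat oxazol-5-yl group, takes the carbon bonded to palladium (the future C2) and sends the oxazole to C3. Chemoselectivity is needed among three carbon–halogen bonds and is secured by the much faster oxidative addition of the aryl iodide to ligand-free palladium than of the aryl bromide or the electron-rich pyrrolyl bromide, while SEM masks the pyrrole N–H and Na2CO3 is mild enough to keep the alkynyl C–Si bond until insertion.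

Step 10
Reactants: 18 6-bromo-3-[2-(5-bromo-1-SEM-pyrrol-2-yl)-1,3-oxazol-5-yl]-4-methoxy-2-(trimethylsilyl)-1H-indole
Product: 20 6-bromo-3-[2-(5-bromo-1H-pyrrol-2-yl)-1,3-oxazol-5-yl]-4-methoxy-1H-indole (target), via SEM-protected 2-H indole 19 (not isolated)
Conditions: n-Bu4NF (1 M in THF, excess), THF, rt, then 65 °C; aq NH4Cl
Reagents that add atoms: none
Why: Fluoride-mediated protodesilylation of the 2-silylindole followed by fluoride-induced fragmentation of the SEM group (attack at silicon, loss of ethene and formaldehyde), both known for N–H indoles and N-SEM pyrroles, with the aryl and pyrrolyl bromides inert to fluoride.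

**Compound list**

1 | 2-methoxy-6-nitroaniline | COc1cccc([N+](=O)[O-])c1N | starting material
2 | 4-bromo-2-methoxy-6-nitroaniline | COc1cc(Br)cc([N+](=O)[O-])c1N | intermediate
3 | 4-bromo-2-methoxy-6-nitrobenzenediazonium hydrogensulfate | COc1cc(Br)cc([N+](=O)[O-])c1[N+]#N.OS(=O)(=O)[O-] | intermediate
4 | 5-bromo-2-iodo-1-methoxy-3-nitrobenzene | COc1cc(Br)cc([N+](=O)[O-])c1I | intermediate
5 | 5-bromo-2-iodo-3-methoxyaniline | COc1cc(Br)cc(N)c1I | intermediate
6 | 1H-pyrrole | c1cc[nH]c1 | starting material
7 | sodium pyrrolide | [Na+].c1cc[n-]c1 | intermediate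
8 | 1-{[2-(trimethylsilyl)ethoxy]methyl}-1H-pyrrole (1-SEM-pyrrole) | C[Si](C)(C)CCOCn1cccc1 | intermediate
9 | 2-bromo-1,3-oxazole | Brc1ncco1 | starting material
10 | (1-SEM-pyrrol-2-yl)lithium | [Li]c1cccn1COCC[Si](C)(C)C | intermediate
11 | (1-SEM-pyrrol-2-yl)zinc chloride | Cl[Zn]c1cccn1COCC[Si](C)(C)C | intermediate
12 | 2-(1-SEM-pyrrol-2-yl)-1,3-oxazole | C[Si](C)(C)CCOCn1cccc1-c1ncco1 | intermediate
13 | 2-(5-bromo-1-SEM-pyrrol-2-yl)-1,3-oxazole | C[Si](C)(C)CCOCn1c(Br)ccc1-c1ncco1 | intermediate
14 | [2-(5-bromo-1-SEM-pyrrol-2-yl)-1,3-oxazol-5-yl]lithium | [Li]c1cnc(-c2ccc(Br)n2COCC[Si](C)(C)C)o1 | intermediate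
15 | 2-(5-bromo-1-SEM-pyrrol-2-yl)-5-iodo-1,3-oxazole | Ic1cnc(-c2ccc(Br)n2COCC[Si](C)(C)C)o1 | intermediate
16 | trimethylsilylacetylene | C[Si](C)(C)C#C | starting material
17 | 2-(5-bromo-1-SEM-pyrrol-2-yl)-5-[(trimethylsilyl)ethynyl]-1,3-oxazole | C[Si](C)(C)C#Cc1cnc(-c2ccc(Br)n2COCC[Si](C)(C)C)o1 | intermediate
18 | 6-bromo-3-[2-(5-bromo-1-SEM-pyrrol-2-yl)-1,3-oxazol-5-yl]-4-methoxy-2-(trimethylsilyl)-1H-indole | COc1cc(Br)cc2[nH]c([Si](C)(C)C)c(-c3cnc(-c4ccc(Br)n4COCC[Si](C)(C)C)o3)c12 | intermediate
19 | 6-bromo-3-[2-(5-bromo-1-SEM-pyrrol-2-yl)-1,3-oxazol-5-yl]-4-methoxy-1H-indole | COc1cc(Br)cc2[nH]cc(-c3cnc(-c4ccc(Br)n4COCC[Si](C)(C)C)o3)c12 | intermediate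
20 | 6-bromo-3-[2-(5-bromo-1H-pyrrol-2-yl)-1,3-oxazol-5-yl]-4-methoxy-1H-indole | COc1cc(Br)cc2[nH]cc(-c3cnc(-c4ccc(Br)[nH]4)o3)c12 | target

**Step count**

Total steps: 10. Longest linear sequence: 7 steps (steps 4 to 10, from pyrrole 6); the aniline branch (steps 1 to 3) joins at step 9.

**Steps most likely to fail**

Step 9 (Larock heteroannulation). Three processes could erode it: oxidative addition of palladium into one of the C–Br bonds at 100 °C; loss of the alkynyl silyl group before insertion, which would remove the regiocontrol; and slow insertion at an arylpalladium centre flanked by NH2 and OMe. Fallback: the indole is taken ready-made and joined to the oxazole by cross-coupling at C3 instead of being built on the alkyne. Purchased 6-bromo-4-methoxy-1H-indole F1 is iodinated at C3 with N-iodosuccinimide in DMF to 6-bromo-3-iodo-4-methoxy-1H-indole F2 and protected with Boc2O/DMAP as tert-butyl 6-bromo-3-iodo-4-methoxyindole-1-carboxylate F3. The fallback sets out from 13, which is lithiated at oxazole C5 to 14 as in step 7 and transmetalated with ZnCl2 to [2-(5-bromo-1-SEM-pyrrol-2-yl)-1,3-oxazol-5-yl]zinc chloride F4. Negishi coupling of F4 with F3 (Pd(PPh3)4, THF, rt to 50 °C) should engage only the C–I bond and give tert-butyl 6-bromo-3-[2-(5-bromo-1-SEM-pyrrol-2-yl)-1,3-oxazol-5-yl]-4-methoxyindole-1-carboxylate F5. K2CO3 in MeOH then removes the indole carbamate, and the route is rejoined at 19, which is taken through the warm fluoride stage of step 10.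

Step 10 (global fluoride deprotection). The C2 protodesilylation is expected to be easy. The SEM cleavage may stall at the N-hydroxymethyl stage, released formaldehyde may re-alkylate the electron-rich rings, and forcing conditions may cause protodebromination of the pyrrole. Fallback: Lewis-acid cleavage in two stages. It sets out from 19, isolated after the room-temperature fluoride stage. BF3·OEt2 in CH2Cl2 at 0 °C fragments the silylethyl ether and gives, after aqueous quench, 6-bromo-3-{2-[5-bromo-1-(hydroxymethyl)pyrrol-2-yl]-1,3-oxazol-5-yl}-4-methoxy-1H-indole F6. Aqueous NH3 in MeOH at rt then expels and scavenges formaldehyde, and the route is rejoined at 20.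

Step 6 (pyrrole bromination). Substitution could stray to the β-position C4 or run on to a dibromide, and the electron-rich bromopyrrole may decompose on handling. Fallback: the bromine is placed before the oxazole is attached, so that its position is fixed by symmetry. It sets out from 8, which with two equivalents of NBS in THF at −78 °C gives 2,5-dibromo-1-SEM-pyrrole F7. One equivalent of n-BuLi at −78 °C performs a single bromine–lithium exchange to (5-bromo-1-SEM-pyrrol-2-yl)lithium F8, and ZnCl2 converts this into (5-bromo-1-SEM-pyrrol-2-yl)zinc chloride F9. Negishi coupling of F9 with 9 under the conditions of step 5 rejoins the route at 13; the activated C2–Br bond of 9 should react far faster than the pyrrolyl bromide.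

**Further compounds**

F1 | step 9 | 6-bromo-4-methoxy-1H-indole | COc1cc(Br)cc2[nH]ccc12
F2 | step 9 | 6-bromo-3-iodo-4-methoxy-1H-indole | COc1cc(Br)cc2[nH]cc(I)c12
F3 | step 9 | tert-butyl 6-bromo-3-iodo-4-methoxyindole-1-carboxylate | COc1cc(Br)cc2c1c(I)cn2C(=O)OC(C)(C)C
F4 | step 9 | [2-(5-bromo-1-SEM-pyrrol-2-yl)-1,3-oxazol-5-yl]zinc chloride | Cl[Zn]c1cnc(-c2ccc(Br)n2COCC[Si](C)(C)C)o1
F5 | step 9 | tert-butyl 6-bromo-3-[2-(5-bromo-1-SEM-pyrrol-2-yl)-1,3-oxazol-5-yl]-4-methoxyindole-1-carboxylate | COc1cc(Br)cc2c1c(-c1cnc(-c3ccc(Br)n3COCC[Si](C)(C)C)o1)cn2C(=O)OC(C)(C)C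
F6 | step 10 | 6-bromo-3-{2-[5-bromo-1-(hydroxymethyl)pyrrol-2-yl]-1,3-oxazol-5-yl}-4-methoxy-1H-indole | COc1cc(Br)cc2[nH]cc(-c3cnc(-c4ccc(Br)n4CO)o3)c12
F7 | step 6 | 2,5-dibromo-1-SEM-pyrrole | C[Si](C)(C)CCOCn1c(Br)ccc1Br
F8 | step 6 | (5-bromo-1-SEM-pyrrol-2-yl)lithium | [Li]c1ccc(Br)n1COCC[Si](C)(C)C
F9 | step 6 | (5-bromo-1-SEM-pyrrol-2-yl)zinc chloride | Cl[Zn]c1ccc(Br)n1COCC[Si](C)(C)C
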